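## Retrosynthetic overview

- The two galloyl esters and all thirteen benzyl ethers are handled last (esterification of the two C3 hydroxyls, then one hydrogenolysis).
- Both pyran rings are opened at O1–C2: each closes by Mitsunobu etherification of a ring A phenol onto a benzylic carbinol with inversion (1S → 2R), which turns an anti carbinol/silyloxy pair into the 2,3-cis chroman.
- The strategy rests on this feature: chroman C2 of one flavan unit is bonded to C7 (tropolone ring) and C2 of the other to C1 (benzo ring) of the benzo[7]annulen-5-one. Both C2–C(sp2) bonds and both C2 carbinol centers are made at once by Rh-catalysed addition of the 1,7-bis(boronic acid) to two molecules of one (R)-α-silyloxy aldehyde that already carries C3, C4 and ring A.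
- The bis(boronic acid) comes from a 1,7-dibromobenzotropolone built from 3,4-dimethoxybenzaldehyde; the aldehyde comes from 3,5-bis(benzyloxy)phenol and methyl (R)-glycidate.
- Ring order: benzo ring (bought) → seven-membered ring (Friedel–Crafts) → tropolone (oxidation, bromination–dehydrobromination) → key step (no ring) → both pyran rings together.

Key step: step 15

Remark on the chemistry: the benzotropolone is taken in the 5-oxo-6-hydroxy form of the given SMILES, and O-benzylation is assumed to fix this benzenoid tautomer.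

## Route

Step 1
Reactants: 1 3,4-dimethoxybenzaldehyde; 2 (3-carboxypropyl)triphenylphosphonium bromide
Product: 4 5-(3,4-dimethoxyphenyl)pent-4-enoic acid (E/Z mixture), via phosphonium ylide 3 (not isolated)
Conditions: KOt-Bu (2.2 equiv), THF, 0 °C → rt; aq. HCl work-up
Reagents that add atoms: none
Why: Wittig olefination of an aryl aldehyde with the carboxylate-bearing non-stabilised ylide should give the styrenyl acid, whose double-bond geometry is irrelevant because it is hydrogenated in step 2.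

Step 2
Reactants: 4 5-(3,4-dimethoxyphenyl)pent-4-enoic acid
Product: 5 5-(3,4-dimethoxyphenyl)pentanoic acid
Conditions: H2 (1 atm), Pd/C, MeOH, rt
Reagents that add atoms: none
Why: Catalytic hydrogenation should saturate the styrenyl double bond without touching the aryl ethers or the acid.

Step 3
Reactants: 5 5-(3,4-dimethoxyphenyl)pentanoic acid
Product: 6 5-(2-bromo-4,5-dimethoxyphenyl)pentanoic acid
Conditions: NBS, MeCN, 0 °C → rt
Reagents that add atoms: N-bromosuccinimide, O=C1CCC(=O)N1Br
Why: Electrophilic aromatic bromination of a 4-alkylveratrole should occur para to a methoxy group and ortho to the chain, which places the future C1 bromine and blocks this carbon for step 4.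

Step 4
Reactants: 6 5-(2-bromo-4,5-dimethoxyphenyl)pentanoic acid
Product: 7 1-bromo-3,4-dimethoxy-6,7,8,9-tetrahydro-5H-benzo[7]annulen-5-one
Conditions: P2O5 in MeSO3H, rt → 45 °C
Reagents that add atoms: none
Why: Intramolecular Friedel–Crafts acylation should close the seven-membered ring at the only free carbon ortho to the chain, which is activated by the adjacent methoxy group, so the ketone ends up peri to the C4 oxygen.

Step 5
Reactants: 7 1-bromo-3,4-dimethoxy-6,7,8,9-tetrahydro-5H-benzo[7]annulen-5-one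
Product: 8 1-bromo-3,4-dimethoxy-8,9-dihydro-5H-benzo[7]annulene-5,6(7H)-dione
Conditions: SeO2, 1,4-dioxane/H2O, reflux
Reagents that add atoms: selenium dioxide, O=[Se]=O
Why: Riley oxidation of the α-methylene group of an aryl alkyl ketone should give the 1,2-dione and so install the C6 oxygen.

Step 6
Reactants: 8 1-bromo-3,4-dimethoxy-8,9-dihydro-5H-benzo[7]annulene-5,6(7H)-dione
Product: 10 1,7-dibromo-6-hydroxy-3,4-dimethoxy-5H-benzo[7]annulen-5-one, via 1-bromobenzotropolone 9 (not isolated)
Conditions: Br2 (2.1 equiv), NaOAc, AcOH, rt then 80 °C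
Reagents that add atoms: bromine, BrBr
Why: Bromination of the enolised dione at C7 and loss of HBr should give the 7,8-unsaturated dione, which tautomerises to the aromatic tropolone 9 (the classical bromination–dehydrobromination tropolone synthesis), and the second equivalent of Br2 should substitute 9 at C7, ortho to the tropolone hydroxyl, because C9 is shielded by the peri bromine and C2 is deactivated by the para carbonyl.

Step 7
Reactants: 10 1,7-dibromo-6-hydroxy-3,4-dimethoxy-5H-benzo[7]annulen-5-one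
Product: 11 1,7-dibromo-3,4,6-trihydroxy-5H-benzo[7]annulen-5-one
Conditions: BBr3, CH2Cl2, −78 °C → rt; MeOH/H2O quench
Reagents that add atoms: none
Why: Lewis acid cleavage of aryl methyl ethers with BBr3 should free the catechol while leaving the tropolone and both C–Br bonds intact.

Step 8
Reactants: 11 1,7-dibromo-3,4,6-trihydroxy-5H-benzo[7]annulen-5-one
Product: 12 3,4,6-tris(benzyloxy)-1,7-dibromo-5H-benzo[7]annulen-5-one
Conditions: BnBr (4 equiv), K2CO3, DMF, 60 °C
Reagents that add atoms: benzyl bromide, BrCc1ccccc1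
Why: Williamson benzylation should cap all three acidic hydroxyls, the tropolone oxygen alkylating as the 6-benzyloxy-5-one because the other tautomeric ether would break the benzene ring.

Step 9
Reactants: 12 3,4,6-tris(benzyloxy)-1,7-dibromo-5H-benzo[7]annulen-5-one
Product: 13 3,4,6-tris(benzyloxy)-1,7-bis(4,4,5,5-tetramethyl-1,3,2-dioxaborolan-2-yl)-5H-benzo[7]annulen-5-one
Conditions: B2pin2 (2.6 equiv), Pd(dppf)Cl2, KOAc, 1,4-dioxane, 85 °C
Reagents that add atoms: bis(pinacolato)diboron, CC1(C)OB(OC1(C)C)B1OC(C)(C)C(C)(C)O1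
Why: Miyaura borylation should convert both the aryl C1–Br and the troponyl C7–Br bonds, the weak base KOAc suppressing Suzuki coupling of the product, and the tropone carbonyl rules out a lithium–halogen exchange route.

Step 10
Reactants: 13 3,4,6-tris(benzyloxy)-1,7-bis(4,4,5,5-tetramethyl-1,3,2-dioxaborolan-2-yl)-5H-benzo[7]annulen-5-one
Product: 14 [3,4,6-tris(benzyloxy)-5-oxo-5H-benzo[7]annulene-1,7-diyl]diboronic acid
Conditions: NaIO4, NH4OAc, acetone/H2O, rt
Reagents that add atoms: water, O
Why: Periodate cleavage of the pinacol released in the hydrolysis equilibrium should drive both boronic esters to the free boronic acids under near-neutral conditions.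

Step 11
Reactants: 15 3,5-bis(benzyloxy)phenol
Product: 16 1,3-bis(benzyloxy)-5-(methoxymethoxy)benzene
Conditions: NaH, MOMCl, THF/DMF, 0 °C → rt
Reagents that add atoms: chloromethyl methyl ether, COCCl
Why: O-alkylation of the phenoxide should install the methoxymethyl ether, which serves as the ortho-directing group in step 12 and as the phenol mask that is removed before ring closure.

Step 12
Reactants: 16 1,3-bis(benzyloxy)-5-(methoxymethoxy)benzene; 17 methyl (R)-glycidate
Product: 20 methyl (R)-3-[2,4-bis(benzyloxy)-6-(methoxymethoxy)phenyl]-2-hydroxypropanoate, via aryllithium 18 (not isolated), via arylmagnesium bromide 19 (not isolated)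
Conditions: n-BuLi (1.0 equiv), THF, 0 °C; MgBr2·OEt2, −40 °C; CuI (10 mol%), then 17, −40 → −10 °C; aqueous work-up
Reagents that add atoms: none
Why: Directed ortho-lithiation between the OMOM and OBn groups, transmetalation to magnesium and CuI-catalysed SN2 opening of the glycidate at its CH2 carbon should give the aryl lactate, the stereocenter of 17 being untouched and carried through as (R).

Step 13
Reactants: 20 methyl (R)-3-[2,4-bis(benzyloxy)-6-(methoxymethoxy)phenyl]-2-hydroxypropanoate
Product: 21 methyl (R)-3-[2,4-bis(benzyloxy)-6-(methoxymethoxy)phenyl]-2-(tert-butyldimethylsilyloxy)propanoate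
Conditions: TBSCl, imidazole, DMF, rt
Reagents that add atoms: tert-butyldimethylsilyl chloride, CC(C)(C)[Si](C)(C)Cl
Why: Silylation of the secondary α-hydroxy ester under mildly basic conditions should give the bulky, non-chelating silyl ether needed for Felkin–Anh control, without epimerisation.

Step 14
Reactants: 21 methyl (R)-3-[2,4-bis(benzyloxy)-6-(methoxymethoxy)phenyl]-2-(tert-butyldimethylsilyloxy)propanoate
Product: 22 (R)-3-[2,4-bis(benzyloxy)-6-(methoxymethoxy)phenyl]-2-(tert-butyldimethylsilyloxy)propanal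
Conditions: i-Bu2AlH (1.1 equiv), CH2Cl2, −78 °C; MeOH, then aq. potassium sodium tartrate
Reagents that add atoms: none
Why: Half-reduction of an α-silyloxy ester by i-Bu2AlH at −78 °C should stop at the aluminium hemiacetal, which releases the aldehyde only on work-up, so neither over-reduction nor epimerisation is expected.

Step 15
Reactants: 14 [3,4,6-tris(benzyloxy)-5-oxo-5H-benzo[7]annulene-1,7-diyl]diboronic acid; 22 (R)-3-[2,4-bis(benzyloxy)-6-(methoxymethoxy)phenyl]-2-(tert-butyldimethylsilyloxy)propanal (two molecules react, 3 equiv used)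
Product: 23 3,4,6-tris(benzyloxy)-1,7-bis{(1S,2R)-3-[2,4-bis(benzyloxy)-6-(methoxymethoxy)phenyl]-2-(tert-butyldimethylsilyloxy)-1-hydroxypropyl}-5H-benzo[7]annulen-5-one
Conditions: [Rh(cod)OH]2 (5 mol%), 1,4-dioxane/H2O (20:1), 25 → 40 °C, argon
Reagents that add atoms: none
Why: Each C–B bond should transmetalate to the hydroxo complex of monovalent rhodium, the resulting aryl (C1) or troponyl (C7) rhodium species inserts the aldehyde C=O, and hydrolysis of the rhodium alkoxide gives the carbinol and regenerates Rh–OH, which is the known Rh-catalysed 1,2-addition of arylboronic acids to aldehydes. No ring closes; only the C7–C2 and C1–C2 bonds are formed. Each new carbinol center is set by the adjacent (R)-silyloxy center through the Felkin–Anh transition state, in which the bulky non-chelating OTBS group lies anti to the incoming carbon, so both arms should independently give the anti (1S,2R) arrangement. The step needs facial selectivity and chemoselectivity for the aldehyde over the tropolone carbonyl and over conjugate addition to the tropone; the first rests on the silyl ether, the second on the C5 carbonyl being flanked by the C4 and C6 benzyloxy groups within an electron-rich vinylogous ester whose β-carbon C7 is the metalated carbon itself and whose C9 is shielded by the peri substituent. Base-free conditions near room temperature with little water and an excess of aldehyde should limit epimerisation of 22 and protodeboronation.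

Step 16
Reactants: 23 the bis(carbinol) of step 15
Product: 25 3,4,6-tris(benzyloxy)-1,7-bis{(1S,2R)-3-[2,4-bis(benzyloxy)-6-hydroxyphenyl]-2-(tert-butyldimethylsilyloxy)-1-hydroxypropyl}-5H-benzo[7]annulen-5-one, via tetrakis(trimethylsilyl) ether 24 (not isolated)
Conditions: TMSOTf (8 equiv), 2,2'-bipyridyl (12 equiv), CH2Cl2, 0 °C; then H2O, rt; NaHCO3 wash
Reagents that add atoms: none
Why: The silyl triflate/bipyridyl pair should convert aryl methoxymethyl ethers into aryl trimethylsilyl ethers under non-protic conditions that spare TBS and benzyl ethers, the carbinols being silylated in passing, and water then hydrolyses all four trimethylsilyl ethers.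

Step 17
Reactants: 25 the bis(phenol) bis(carbinol) of step 16
Product: 26 3,4,6-tris(benzyloxy)-1,7-bis[(2R,3R)-5,7-bis(benzyloxy)-3-(tert-butyldimethylsilyloxy)chroman-2-yl]-5H-benzo[7]annulen-5-one
Conditions: PPh3 (3 equiv), DIAD (3 equiv), THF, 0 °C → rt, dilute
Reagents that add atoms: none
Why: Intramolecular Mitsunobu etherification (6-exo-tet attack of each ring A phenol on the oxyphosphonium-activated benzylic carbon) should close both pyran rings with inversion, turning each (1S) carbinol into (2R) and so giving the 2,3-cis relationship while C3 is untouched.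

Step 18
Reactants: 26 the bis(silyloxychroman) of step 17
Product: 27 3,4,6-tris(benzyloxy)-1,7-bis[(2R,3R)-5,7-bis(benzyloxy)-3-hydroxychroman-2-yl]-5H-benzo[7]annulen-5-one
Conditions: Bu4NF, AcOH, THF, 0 °C → rt
Reagents that add atoms: none
Why: Buffered fluoride should cleave the two secondary silyl ethers, and with no free phenol on the chromans there is no ring-opening path that could epimerise C2.

Step 19
Reactants: 27 the bis(chroman-3-ol) of step 18; 28 3,4,5-tris(benzyloxy)benzoic acid (two molecules react, 3 equiv used)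
Product: 29 3,4,6-tris(benzyloxy)-1,7-bis{(2R,3R)-5,7-bis(benzyloxy)-3-[3,4,5-tris(benzyloxy)benzoyloxy]chroman-2-yl}-5H-benzo[7]annulen-5-one
Conditions: DCC, DMAP, CH2Cl2, rt
Reagents that add atoms: none
Why: Steglich esterification should acylate the two hindered axial C3 hydroxyls, the only free hydroxyls in 27, with retention at C3.

Step 20
Reactants: 29 the fully benzylated digallate of step 19
Product: 30 3,4,6-trihydroxy-1,7-bis[(2R,3R)-5,7-dihydroxy-3-(3,4,5-trihydroxybenzoyloxy)chroman-2-yl]-5H-benzo[7]annulen-5-one (CNP0283148.1)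
Conditions: H2 (1 atm), Pd(OH)2/C, THF/MeOH, rt; filtration under argon
Reagents that add atoms: none
Why: Mild hydrogenolysis should remove all thirteen benzyl ethers (three tropolone, four ring A, six galloyl) while leaving the gallate esters, the chroman C2–O bonds and the tropolone ring intact.

## Compound list

1 | 3,4-dimethoxybenzaldehyde | COc1ccc(C=O)cc1OC | starting material
2 | (3-carboxypropyl)triphenylphosphonium bromide | [Br-].OC(=O)CCC[P+](c1ccccc1)(c1ccccc1)c1ccccc1 | starting material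
3 | potassium 4-(triphenylphosphoranylidene)butanoate (ylide) | [K+].[O-]C(=O)CCC=P(c1ccccc1)(c1ccccc1)c1ccccc1 | intermediate (not isolated)
4 | 5-(3,4-dimethoxyphenyl)pent-4-enoic acid (E/Z mixture, geometry left open) | COc1ccc(C=CCCC(=O)O)cc1OC | intermediate
5 | 5-(3,4-dimethoxyphenyl)pentanoic acid | COc1ccc(CCCCC(=O)O)cc1OC | intermediate
6 | 5-(2-bromo-4,5-dimethoxyphenyl)pentanoic acid | COc1cc(Br)c(CCCCC(=O)O)cc1OC | intermediate
7 | 1-bromo-3,4-dimethoxy-6,7,8,9-tetrahydro-5H-benzo[7]annulen-5-one | COc1cc(Br)c2CCCCC(=O)c2c1OC | intermediate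
8 | 1-bromo-3,4-dimethoxy-8,9-dihydro-5H-benzo[7]annulene-5,6(7H)-dione | COc1cc(Br)c2CCCC(=O)C(=O)c2c1OC | intermediate
9 | 1-bromo-6-hydroxy-3,4-dimethoxy-5H-benzo[7]annulen-5-one | COc1cc(Br)c2cccc(O)c(=O)c2c1OC | intermediate (not isolated)
10 | 1,7-dibromo-6-hydroxy-3,4-dimethoxy-5H-benzo[7]annulen-5-one | COc1cc(Br)c2ccc(Br)c(O)c(=O)c2c1OC | intermediate
11 | 1,7-dibromo-3,4,6-trihydroxy-5H-benzo[7]annulen-5-one | Oc1cc(Br)c2ccc(Br)c(O)c(=O)c2c1O | intermediate
12 | 3,4,6-tris(benzyloxy)-1,7-dibromo-5H-benzo[7]annulen-5-one | O=c1c(OCc2ccccc2)c(Br)ccc2c(Br)cc(OCc3ccccc3)c(OCc3ccccc3)c12 | intermediate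
13 | 3,4,6-tris(benzyloxy)-1,7-bis(4,4,5,5-tetramethyl-1,3,2-dioxaborolan-2-yl)-5H-benzo[7]annulen-5-one | O=c1c(OCc2ccccc2)c(B3OC(C)(C)C(C)(C)O3)ccc2c(B3OC(C)(C)C(C)(C)O3)cc(OCc3ccccc3)c(OCc3ccccc3)c12 | intermediate
14 | [3,4,6-tris(benzyloxy)-5-oxo-5H-benzo[7]annulene-1,7-diyl]diboronic acid | O=c1c(OCc2ccccc2)c(B(O)O)ccc2c(B(O)O)cc(OCc3ccccc3)c(OCc3ccccc3)c12 | intermediate (key-step precursor)
15 | 3,5-bis(benzyloxy)phenol | Oc1cc(OCc2ccccc2)cc(OCc2ccccc2)c1 | starting material
16 | 1,3-bis(benzyloxy)-5-(methoxymethoxy)benzene | COCOc1cc(OCc2ccccc2)cc(OCc2ccccc2)c1 | intermediate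
17 | methyl (R)-glycidate [methyl (2R)-oxirane-2-carboxylate] | COC(=O)[C@H]1CO1 | starting material
18 | [2,4-bis(benzyloxy)-6-(methoxymethoxy)phenyl]lithium | [Li]c1c(OCc2ccccc2)cc(OCc2ccccc2)cc1OCOC | intermediate (not isolated)
19 | [2,4-bis(benzyloxy)-6-(methoxymethoxy)phenyl]magnesium bromide | Br[Mg]c1c(OCc2ccccc2)cc(OCc2ccccc2)cc1OCOC | intermediate (not isolated)
20 | methyl (R)-3-[2,4-bis(benzyloxy)-6-(methoxymethoxy)phenyl]-2-hydroxypropanoate | COC(=O)[C@H](O)Cc1c(OCc2ccccc2)cc(OCc2ccccc2)cc1OCOC | intermediate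
21 | methyl (R)-3-[2,4-bis(benzyloxy)-6-(methoxymethoxy)phenyl]-2-(tert-butyldimethylsilyloxy)propanoate | COC(=O)[C@H](O[Si](C)(C)C(C)(C)C)Cc1c(OCc2ccccc2)cc(OCc2ccccc2)cc1OCOC | intermediate
22 | (R)-3-[2,4-bis(benzyloxy)-6-(methoxymethoxy)phenyl]-2-(tert-butyldimethylsilyloxy)propanal | O=C[C@H](O[Si](C)(C)C(C)(C)C)Cc1c(OCc2ccccc2)cc(OCc2ccccc2)cc1OCOC | intermediate (key-step precursor)
23 | 3,4,6-tris(benzyloxy)-1,7-bis{(1S,2R)-3-[2,4-bis(benzyloxy)-6-(methoxymethoxy)phenyl]-2-(tert-butyldimethylsilyloxy)-1-hydroxypropyl}-5H-benzo[7]annulen-5-one | CC(C)(C)[Si](C)(C)O[C@H](Cc1c(OCc2ccccc2)cc(OCc2ccccc2)cc1OCOC)[C@@H](O)c1ccc2c([C@H](O)[C@H](O[Si](C)(C)C(C)(C)C)Cc3c(OCc4ccccc4)cc(OCc4ccccc4)cc3OCOC)cc(OCc3ccccc3)c(OCc3ccccc3)c2c(=O)c1OCc1ccccc1 | intermediate (key-step product)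
24 | tetrakis(trimethylsilyl) ether of 25 (two aryl and two carbinol O–SiMe3 groups) | CC(C)(C)[Si](C)(C)O[C@H](Cc1c(OCc2ccccc2)cc(OCc2ccccc2)cc1O[Si](C)(C)C)[C@@H](O[Si](C)(C)C)c1ccc2c([C@H](O[Si](C)(C)C)[C@H](O[Si](C)(C)C(C)(C)C)Cc3c(OCc4ccccc4)cc(OCc4ccccc4)cc3O[Si](C)(C)C)cc(OCc3ccccc3)c(OCc3ccccc3)c2c(=O)c1OCc1ccccc1 | intermediate (not isolated)
25 | 3,4,6-tris(benzyloxy)-1,7-bis{(1S,2R)-3-[2,4-bis(benzyloxy)-6-hydroxyphenyl]-2-(tert-butyldimethylsilyloxy)-1-hydroxypropyl}-5H-benzo[7]annulen-5-one | CC(C)(C)[Si](C)(C)O[C@H](Cc1c(OCc2ccccc2)cc(OCc2ccccc2)cc1O)[C@@H](O)c1ccc2c([C@H](O)[C@H](O[Si](C)(C)C(C)(C)C)Cc3c(OCc4ccccc4)cc(OCc4ccccc4)cc3O)cc(OCc3ccccc3)c(OCc3ccccc3)c2c(=O)c1OCc1ccccc1 | intermediate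
26 | 3,4,6-tris(benzyloxy)-1,7-bis[(2R,3R)-5,7-bis(benzyloxy)-3-(tert-butyldimethylsilyloxy)chroman-2-yl]-5H-benzo[7]annulen-5-one | CC(C)(C)[Si](C)(C)O[C@@H]1Cc2c(OCc3ccccc3)cc(OCc3ccccc3)cc2O[C@@H]1c1ccc2c([C@H]3Oc4cc(OCc5ccccc5)cc(OCc5ccccc5)c4C[C@H]3O[Si](C)(C)C(C)(C)C)cc(OCc3ccccc3)c(OCc3ccccc3)c2c(=O)c1OCc1ccccc1 | intermediate
27 | 3,4,6-tris(benzyloxy)-1,7-bis[(2R,3R)-5,7-bis(benzyloxy)-3-hydroxychroman-2-yl]-5H-benzo[7]annulen-5-one | O[C@@H]1Cc2c(OCc3ccccc3)cc(OCc3ccccc3)cc2O[C@@H]1c1ccc2c([C@H]3Oc4cc(OCc5ccccc5)cc(OCc5ccccc5)c4C[C@H]3O)cc(OCc3ccccc3)c(OCc3ccccc3)c2c(=O)c1OCc1ccccc1 | intermediate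
28 | 3,4,5-tris(benzyloxy)benzoic acid | O=C(O)c1cc(OCc2ccccc2)c(OCc2ccccc2)c(OCc2ccccc2)c1 | starting material
29 | 3,4,6-tris(benzyloxy)-1,7-bis{(2R,3R)-5,7-bis(benzyloxy)-3-[3,4,5-tris(benzyloxy)benzoyloxy]chroman-2-yl}-5H-benzo[7]annulen-5-one | O=C(O[C@@H]1Cc2c(OCc3ccccc3)cc(OCc3ccccc3)cc2O[C@@H]1c1ccc2c([C@H]3Oc4cc(OCc5ccccc5)cc(OCc5ccccc5)c4C[C@H]3OC(=O)c3cc(OCc4ccccc4)c(OCc4ccccc4)c(OCc4ccccc4)c3)cc(OCc3ccccc3)c(OCc3ccccc3)c2c(=O)c1OCc1ccccc1)c1cc(OCc2ccccc2)c(OCc2ccccc2)c(OCc2ccccc2)c1 | intermediate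
30 | 3,4,6-trihydroxy-1,7-bis[(2R,3R)-5,7-dihydroxy-3-(3,4,5-trihydroxybenzoyloxy)chroman-2-yl]-5H-benzo[7]annulen-5-one (CNP0283148.1) | O=C(O[C@@H]1Cc2c(O)cc(O)cc2O[C@@H]1c1ccc2c([C@H]3Oc4cc(O)cc(O)c4C[C@H]3OC(=O)c3cc(O)c(O)c(O)c3)cc(O)c(O)c2c(=O)c1O)c1cc(O)c(O)c(O)c1 | target

## Count and risks

Total steps: 20. Longest linear sequence: 16 steps (steps 1–10 and 15–20, from 3,4-dimethoxybenzaldehyde); the aldehyde branch (steps 11–14) joins at step 15.

Steps most likely to fail:

1. Step 15 (key step). The troponyl–rhodium intermediate at C7 is electron-poor and may insert the aldehyde slowly, so protodeboronation could win on one arm. Felkin–Anh discrimination may also be incomplete, giving epimeric carbinols. The fallback sets out from 21 and 14 and returns at 23. Saponification of 21 (LiOH, THF/H2O, 0 °C) should give (R)-3-[2,4-bis(benzyloxy)-6-(methoxymethoxy)phenyl]-2-(tert-butyldimethylsilyloxy)propanoic acid F1. Thioesterification (PhSH, DCC, cat. DMAP, CH2Cl2) should give the S-phenyl thioester F2. Liebeskind–Srogl coupling of 14 with two equivalents of F2 (Pd2(dba)3, tri(2-furyl)phosphine, copper thiophene-2-carboxylate Cu(O2CC4H3S), THF, 50 °C) should give the 1,7-bis(α-silyloxy ketone) F3 under neutral conditions. Corey–Bakshi–Shibata reduction of F3 ((S)-2-methyl-CBS-oxazaborolidine, catecholborane, toluene, −78 °C), under reagent control, should give the (1S) carbinols of 23. A mixture of carbinol epimers from step 15 can be converged the same way after oxidation to F3 with Dess–Martin periodinane.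

2. Step 17 (double Mitsunobu closure). The oxyphosphonium ion of the benzo-ring arm is para to a benzyloxy group and may ionise, so inversion could be incomplete; alternatively the congested carbinols may not be activated at all. The fallback sets out from 25 and returns at 27. Bu4NF/AcOH should remove both silyl ethers to give the bis(phenol) tetraol F4 with two anti-1,2-diols. HC(OEt)3 and pyridinium p-toluenesulfonate in 1,2-dichloroethane (rt → 60 °C) should convert each diol into a 2-ethoxy-1,3-dioxolane that ionises to a dioxolan-2-ylium ion. The ring A phenol opens this ion at the benzylic carbon from the face opposite the bridging oxygen, again with inversion, to give the bis(cis-chroman 3-O-formate) F5. The neighbouring-group bridge should hold the configuration where a free oxyphosphonium ion would lose it. K2CO3/MeOH then cleaves the formates to 27.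

3. Step 9 (double borylation, with its consequence in step 10). Reductive debromination or homocoupling may occur at the troponyl C7–Br bond, and the C7 boronate may protodeboronate during pinacol cleavage. The fallback sets out from 12 and returns at 23, bypassing 13 and 14. Stannylation (Me3SnSnMe3, Pd(PPh3)4, toluene, 100 °C) should give the 1,7-bis(trimethylstannyl) compound F6. The known Rh-catalysed addition of aryl- and alkenylstannanes to aldehydes ([Rh(cod)(MeCN)2]BF4, THF, 60 °C) with 22 should then give 23 under the same Felkin–Anh control.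

Further compounds
F1 | step 15 | (R)-3-[2,4-bis(benzyloxy)-6-(methoxymethoxy)phenyl]-2-(tert-butyldimethylsilyloxy)propanoic acid | OC(=O)[C@H](O[Si](C)(C)C(C)(C)C)Cc1c(OCc2ccccc2)cc(OCc2ccccc2)cc1OCOC
F2 | step 15 | S-phenyl (R)-3-[2,4-bis(benzyloxy)-6-(methoxymethoxy)phenyl]-2-(tert-butyldimethylsilyloxy)propanethioate | O=C(Sc1ccccc1)[C@H](O[Si](C)(C)C(C)(C)C)Cc1c(OCc2ccccc2)cc(OCc2ccccc2)cc1OCOC
F3 | step 15 | 3,4,6-tris(benzyloxy)-1,7-bis{(R)-3-[2,4-bis(benzyloxy)-6-(methoxymethoxy)phenyl]-2-(tert-butyldimethylsilyloxy)propanoyl}-5H-benzo[7]annulen-5-one | CC(C)(C)[Si](C)(C)O[C@H](Cc1c(OCc2ccccc2)cc(OCc2ccccc2)cc1OCOC)C(=O)c1ccc2c(C(=O)[C@H](O[Si](C)(C)C(C)(C)C)Cc3c(OCc4ccccc4)cc(OCc4ccccc4)cc3OCOC)cc(OCc3ccccc3)c(OCc3ccccc3)c2c(=O)c1OCc1ccccc1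
F4 | step 17 | 3,4,6-tris(benzyloxy)-1,7-bis{(1S,2R)-3-[2,4-bis(benzyloxy)-6-hydroxyphenyl]-1,2-dihydroxypropyl}-5H-benzo[7]annulen-5-one | O[C@H](Cc1c(OCc2ccccc2)cc(OCc2ccccc2)cc1O)[C@@H](O)c1ccc2c([C@H](O)[C@H](O)Cc3c(OCc4ccccc4)cc(OCc4ccccc4)cc3O)cc(OCc3ccccc3)c(OCc3ccccc3)c2c(=O)c1OCc1ccccc1
F5 | step 17 | 3,4,6-tris(benzyloxy)-1,7-bis[(2R,3R)-5,7-bis(benzyloxy)-3-(formyloxy)chroman-2-yl]-5H-benzo[7]annulen-5-one | O=CO[C@@H]1Cc2c(OCc3ccccc3)cc(OCc3ccccc3)cc2O[C@@H]1c1ccc2c([C@H]3Oc4cc(OCc5ccccc5)cc(OCc5ccccc5)c4C[C@H]3OC=O)cc(OCc3ccccc3)c(OCc3ccccc3)c2c(=O)c1OCc1ccccc1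
F6 | step 9 | 3,4,6-tris(benzyloxy)-1,7-bis(trimethylstannyl)-5H-benzo[7]annulen-5-one | O=c1c(OCc2ccccc2)c([Sn](C)(C)C)ccc2c([Sn](C)(C)C)cc(OCc3ccccc3)c(OCc3ccccc3)c12
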